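We read both flasks at 1.5 min, so we first ask whether that time matters.

    gas ⇌ second nucleophile, rate k1*(csat - [second nucleophile]) (k1 = 8.22 s⁻¹, csat = 0.39 mM)
    crystals ⇌ target, rate k2*(cs2 - [target]) while solid is left; crystals form when [target] > cs2 (cs2 = 0.92 mM, k2 = 1.14 s⁻¹)
    substrate → intermediate (k3 = 0.149 s⁻¹)
    second nucleophile + intermediate → other capture product (k4 = 71.4 L mol⁻¹ s⁻¹)
    first nucleophile + intermediate → target (k5 = 17.5 L mol⁻¹ s⁻¹)
    intermediate → solvolysis product (k6 = 0.406 s⁻¹)

all flasks: substrate 0.010 M; gas 0.39 mM (held); time 1.5 min
- green: first nucleophile 0.0300 M
- blue: first nucleophile 0.0150 M

- amounts and yields of target count crystals too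
- given per volume of solution although it is solid: crystals
- at the start none of second nucleophile is dissolved
- run time (green): 1.5 min

- which of the two there is more of at the end, green (target / solvolysis product)
- which of the two there is more of at the end, blue (target / solvolysis product)
- final target, as a percentage of the substrate charged, in green
- final target, as a percentage of the substrate charged, in blue

**Time.** The substrate has a half-life of 4.65 s, and solvolysis by itself gives the intermediate one of 1.71 s. Both are far shorter than the run, and the substrate left at the reading is <0.001% of its charge. So by hand the time drops out, and the question becomes how the intermediate divides.

**Gas.** Dissolved second nucleophile comes up to 0.39 mM in about 0.122 s, which is faster than the substrate reacts. Its capture then runs at 0.0278 s⁻¹, slower than solvolysis at 0.406 s⁻¹.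

**First nucleophile.** We divide the two other exits by 17.5 L mol⁻¹ s⁻¹ and get 0.0248 M. This is the even-split amount: the amount of first nucleophile at which the intermediate goes to target as fast as to its other exits. Its inverse is a selectivity factor. The share going to target is then

share = amount / (amount + even-split amount)

**Substrate.** It enters through the drawdown of first nucleophile, so we take the amount at the midpoint of target formation:

green: share at the charge 54.8%; midpoint amount 0.0273 M; target 52.4%

blue: share at the charge 37.7%; midpoint amount 0.0131 M; target 34.6%

The remainder divides by the two rates, which gives solvolysis product 44.6% in green and 61.2% in blue. By hand, target leads in green and solvolysis product leads in blue.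

**Solubility.** Green should hold more target than dissolves, and so should blue. But crystals count as target, and no step returns target to intermediate, so the solubility stays out of the reckoning.

The forecast says target for green and solvolysis product for blue, with 52.4% and 34.7% of target. Its maker writes: “I allowed for depletion of the first nucleophile”. In green and in blue its target figures lie close to mine .

Green ends with 52.4% target and 44.6% solvolysis product, blue with 34.7% and 61.1%.

In blue at 0.0775 min, the intermediate has a half-life of 2.9 s by first nucleophile and 1.7 s by solvolysis, shorter by solvolysis, and that first half-life corresponds to 0.0137 M of first nucleophile, less than the even-split amount. In the neighbour of blue charged with 0.060 M, which is more than the even-split amount, the midpoint share is 69.5% and the flask ends with 69.5% target.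

The constants used here are made up; the rest is arithmetic.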